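## Retrosynthetic overview

1. The ten-membered ring is closed last, at C1–C2 (germacrane numbering), by intramolecular B-alkyl Suzuki–Miyaura coupling of a (Z)-vinyl iodide with a 9-BBN borane; it is the second ring formed.
2. The C6 ester comes from Mitsunobu inversion; C6–C7 and the exo-methylene come from an indium Barbier allylation of a (4R)-4-vinyl lactol with a 3-(bromomethyl)butenolide.
3. Key step: a catalytic enantioselective vinylogous Mukaiyama aldol of a 2-silyloxyfuran with (Z)-3-iodo-2-methylpropenal forges C8–C9, sets C8 and C9, and converts the aromatic furan into the lactone ring (formed first).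
4. The silyloxyfuran and the vinyl lactol both derive from furan-2(5H)-one, made by oxidation of furfural; the Z-iodoenal comes from propargyl alcohol.

Assumption: locants C1–C15 are germacrane locants of the target (C8–O lactone, C6 ester, C9–OH, C15 = CH2OH, C1=C10 olefin, C14 = methyl); TBS = tert-butyldimethylsilyl.
Assumption: (R)-BINAP gives the (4R)-lactone 5 and (S)-BINOL gives (5R,1′R)-14; if either sense is reversed, the ligand antipode is used.
Assumption: the indium allylation follows the closed chair model (γ-substituent locked trans to CH2In), giving the 6R alcohol, hence esterification with inversion.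

## Route

Step 1
Reactants: 1 furfural (furan-2-carbaldehyde)
Product: 3 furan-2(5H)-one, via furan-2(3H)-one 2 (not isolated)
Conditions: 30 % H2O2, HCO2H, Na2SO4, K2CO3 (cat.), CH2Cl2–H2O, reflux; then Et3N (cat.), rt
Reagents that add atoms: hydrogen peroxide, OO
Why: Baeyer–Villiger oxidation of the aldehyde by performic acid gives 2-furyl formate, whose hydrolysis and tautomerisation give the β,γ-unsaturated lactone that the amine isomerises into conjugation; no stereocentre is formed.

Step 2
Reactants: 3 furan-2(5H)-one; 4 potassium ethenyl(trifluoro)borate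
Product: 5 (4R)-4-ethenyloxolan-2-one
Conditions: Rh(cod)2PF6 (3 mol %), (R)-BINAP (3.3 mol %), toluene–H2O (10:1), 100 °C
Reagents that add atoms: none
Why: Rhodium-catalysed asymmetric conjugate addition (Hayashi–Miyaura type) delivers the vinyl group to one enantioface of the butenolide β-carbon under control of the BINAP ligand, setting the centre that becomes C4.

Step 3
Reactants: 5 (4R)-4-ethenyloxolan-2-one
Product: 6 (4R)-4-ethenyloxolan-2-ol (lactol, anomer mixture)
Conditions: iBu2AlH (1.05 equiv), CH2Cl2, −78 °C; aqueous sodium potassium tartrate work-up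
Reagents that add atoms: none
Why: Partial reduction of the lactone stops at the lactol because the tetrahedral aluminium alkoxide is stable at −78 °C; C4 is untouched and the anomeric centre is of no consequence.

Step 4
Reactants: 3 furan-2(5H)-one; 7 formaldehyde (37 % aqueous)
Product: 8 3-(hydroxymethyl)furan-2(5H)-one
Conditions: imidazole (1.0 equiv), THF–H2O (1:1), rt
Reagents that add atoms: none
Why: Morita–Baylis–Hillman reaction, in which reversible conjugate addition of the amine makes the α-carbon nucleophilic towards formaldehyde and elimination of the amine restores the butenolide; no stereocentre is formed.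

Step 5
Reactants: 8 3-(hydroxymethyl)furan-2(5H)-one
Product: 9 tert-butyl[(2-{[tert-butyl(dimethyl)silyl]oxy}furan-3-yl)methoxy]dimethylsilane
Conditions: TBSOTf (2.2 equiv), Et3N (3 equiv), CH2Cl2, 0 °C
Reagents that add atoms: tert-butyldimethylsilyl trifluoromethanesulfonate, CC(C)(C)[Si](C)(C)OS(=O)(=O)C(F)(F)F
Why: Silylation of the primary alcohol plus soft enolisation (γ-deprotonation) and O-silylation of the butenolide give the aromatic 2-silyloxyfuran; no stereocentre is formed.

Step 6
Reactants: 10 prop-2-yn-1-ol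
Product: 12 (Z)-3-iodo-2-methylprop-2-en-1-ol, via bromomagnesium (Z)-3-(bromomagnesio)-2-methylprop-2-en-1-olate 11 (not isolated)
Conditions: MeMgBr (2.5 equiv), CuI (10 mol %), THF, −10 °C to rt; then I2 (1.2 equiv), −78 °C to 0 °C
Reagents that add atoms: methylmagnesium bromide, C[Mg]Br; iodine, II
Why: Copper-catalysed anti-carbomagnesiation of the propargylic alkoxide puts methyl on C2 and magnesium on C3 cis to the CH2O group (chelate), and iodinolysis with retention fixes the Z geometry of the future C1=C10 olefin.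

Step 7
Reactants: 12 (Z)-3-iodo-2-methylprop-2-en-1-ol
Product: 13 (Z)-3-iodo-2-methylprop-2-enal
Conditions: activated MnO2 (15 equiv), CH2Cl2, rt, dark; used at once
Reagents that add atoms: none
Why: Allylic alcohol oxidation on manganese dioxide under neutral conditions leaves the Z-iodoalkene unchanged.

Step 8
Reactants: 9 bis-silyl furan; 13 (Z)-3-iodo-2-methylprop-2-enal
Product: 14 (5R)-3-{[(TBS)oxy]methyl}-5-[(1R,2Z)-1-[(TBS)oxy]-3-iodo-2-methylprop-2-en-1-yl]furan-2(5H)-one
Conditions: Ti(OiPr)4 (20 mol %), (S)-BINOL (20 mol %), Et2O, −20 °C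
Reagents that add atoms: none
Why: Enantioselective vinylogous Mukaiyama aldol in which C5 of the furan attacks the titanium–BINOLate-bound enal through an open transition state, so the furan loses its aromaticity to become the butenolide, the threo (5R,1′R) pair C8/C9 is set, and silyl transfer to the new alkoxide leaves C9–O as its TBS ether.

Step 9
Reactants: 14
Product: 15 (5R)-3-(bromomethyl)-5-[(1R,2Z)-1-[(TBS)oxy]-3-iodo-2-methylprop-2-en-1-yl]furan-2(5H)-one
Conditions: Ph3PBr2 (1.2 equiv), CH2Cl2, 0 °C
Reagents that add atoms: dibromotriphenylphosphorane, BrP(Br)(c1ccccc1)(c1ccccc1)c1ccccc1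
Why: Direct silyl ether to bromide exchange (oxyphosphonium formation, then SN2 by bromide) occurs at the primary allylic position only, and the hindered secondary silyl ether and both stereocentres are untouched.

Step 10
Reactants: 15 allylic bromide; 6 (4R)-4-ethenyloxolan-2-ol
Product: 17 (4S,5R)-4-[(1R,3R)-1-hydroxy-3-(hydroxymethyl)pent-4-en-1-yl]-5-[(1R,2Z)-1-[(TBS)oxy]-3-iodo-2-methylprop-2-en-1-yl]-3-methylideneoxolan-2-one, via allylindium dibromide 16 (not isolated)
Conditions: In powder (1.5 equiv), THF–H2O (1:1), rt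
Reagents that add atoms: indium, [In] (present only in 16)
Why: Barbier allylation in which the allylindium adds through its γ-carbon (C7) to the open hydroxy-aldehyde form of the lactol in a closed chair transition state, anti to the C8 side chain (7S, trans-lactone) and with the aldehyde residue equatorial (6R), while the double bond shifts to the exo-methylene.

Step 11
Reactants: 17
Product: 18 (4S,5R)-4-[(1R,3R)-3-{[(TBS)oxy]methyl}-1-hydroxypent-4-en-1-yl]-5-[(1R,2Z)-1-[(TBS)oxy]-3-iodo-2-methylprop-2-en-1-yl]-3-methylideneoxolan-2-one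
Conditions: TBSCl (1.1 equiv), Et3N (1.5 equiv), DMAP (5 mol %), CH2Cl2, 0 °C
Reagents that add atoms: tert-butyldimethylsilyl chloride, CC(C)(C)[Si](C)(C)Cl
Why: Selective silylation of the primary C15 hydroxyl over the hindered secondary C6 hydroxyl; no stereocentre is affected.

Step 12
Reactants: 18; 19 (2R)-2-methylbutanoic acid
Product: 20 (1S,3R)-3-{[(TBS)oxy]methyl}-1-{(2R,3S)-2-[(1R,2Z)-1-[(TBS)oxy]-3-iodo-2-methylprop-2-en-1-yl]-4-methylidene-5-oxooxolan-3-yl}pent-4-en-1-yl (2R)-2-methylbutanoate
Conditions: PPh3 (2 equiv), DIAD (2 equiv), toluene, 0 °C to rt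
Reagents that add atoms: none
Why: Mitsunobu esterification, in which the carboxylate displaces the oxyphosphonium group by SN2 with inversion, turns the 6R alcohol into the 6S ester without touching the α-centre of the acid.

Step 13
Reactants: 20
Product: 22 9,15-bis-O-TBS ether of the target (ten-membered ring closed), via B-alkyl-9-BBN borane 21 (not isolated)
Conditions: 9-BBN-H (1.3 equiv), THF, 0 °C to rt; then slow addition to PdCl2(dppf) (20 mol %), AsPh3 (40 mol %), Cs2CO3 (3 equiv), DMF–THF–H2O, 50 °C, 1 mM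
Reagents that add atoms: 9-borabicyclo[3.3.1]nonane, [H]B1C2CCCC1CCC2 (present only in 21)
Why: Anti-Markovnikov hydroboration of the terminal vinyl group followed by intramolecular B-alkyl Suzuki–Miyaura coupling with the vinyl iodide closes the ring at C1–C2 with retention of the Z geometry; no stereocentre is formed.

Step 14
Reactants: 22
Product: 23 target, (1(10)Z,4S,6S,7S,8R,9R)-9,15-dihydroxy-6-{[(2R)-2-methylbutanoyl]oxy}germacra-1(10),11(13)-dien-12,8-olide
Conditions: HF·pyridine, pyridine–THF, 0 °C to rt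
Reagents that add atoms: none
Why: Buffered fluoride cleavage of both silyl ethers leaves the α-methylene lactone, the ester and the allylic alcohol intact.

## Compound list

1 | furfural (furan-2-carbaldehyde) | O=Cc1ccco1 | starting material
2 | furan-2(3H)-one | O=C1CC=CO1 | intermediate
3 | furan-2(5H)-one | O=C1C=CCO1 | intermediate
4 | potassium ethenyl(trifluoro)borate | [K+].C=C[B-](F)(F)F | starting material
5 | (4R)-4-ethenyloxolan-2-one | O=C1C[C@@H](CO1)C=C | intermediate
6 | (4R)-4-ethenyloxolan-2-ol | OC1C[C@@H](CO1)C=C | intermediate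
7 | formaldehyde | C=O | starting material
8 | 3-(hydroxymethyl)furan-2(5H)-one | O=C1OCC=C1CO | intermediate
9 | tert-butyl[(2-{[tert-butyl(dimethyl)silyl]oxy}furan-3-yl)methoxy]dimethylsilane | CC(C)(C)[Si](C)(C)OCc1ccoc1O[Si](C)(C)C(C)(C)C | intermediate
10 | prop-2-yn-1-ol | C#CCO | starting material
11 | bromomagnesium (Z)-3-(bromomagnesio)-2-methylprop-2-en-1-olate | Br[Mg]/C=C(/C)CO[Mg]Br | intermediate
12 | (Z)-3-iodo-2-methylprop-2-en-1-ol | I/C=C(/C)CO | intermediate
13 | (Z)-3-iodo-2-methylprop-2-enal | I/C=C(/C)C=O | intermediate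
14 | (5R)-3-{[(TBS)oxy]methyl}-5-[(1R,2Z)-1-[(TBS)oxy]-3-iodo-2-methylprop-2-en-1-yl]furan-2(5H)-one | O=C1O[C@H](C=C1CO[Si](C)(C)C(C)(C)C)[C@H](O[Si](C)(C)C(C)(C)C)/C(C)=C\I | intermediate
15 | (5R)-3-(bromomethyl)-5-[(1R,2Z)-1-[(TBS)oxy]-3-iodo-2-methylprop-2-en-1-yl]furan-2(5H)-one | O=C1O[C@H](C=C1CBr)[C@H](O[Si](C)(C)C(C)(C)C)/C(C)=C\I | intermediate
16 | allylindium dibromide from 15 (indium on C13) | O=C1O[C@H](C=C1C[In](Br)Br)[C@H](O[Si](C)(C)C(C)(C)C)/C(C)=C\I | intermediate
17 | (4S,5R)-4-[(1R,3R)-1-hydroxy-3-(hydroxymethyl)pent-4-en-1-yl]-5-[(1R,2Z)-1-[(TBS)oxy]-3-iodo-2-methylprop-2-en-1-yl]-3-methylideneoxolan-2-one | C=C1C(=O)O[C@H]([C@@H]1[C@H](O)C[C@@H](CO)C=C)[C@H](O[Si](C)(C)C(C)(C)C)/C(C)=C\I | intermediate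
18 | 15-O-TBS ether of 17 | C=C1C(=O)O[C@H]([C@@H]1[C@H](O)C[C@@H](CO[Si](C)(C)C(C)(C)C)C=C)[C@H](O[Si](C)(C)C(C)(C)C)/C(C)=C\I | intermediate
19 | (2R)-2-methylbutanoic acid | CC[C@@H](C)C(=O)O | starting material
20 | (6S)-(2R)-2-methylbutanoate of 18 (C6 inverted) | C=C1C(=O)O[C@H]([C@@H]1[C@@H](OC(=O)[C@H](C)CC)C[C@@H](CO[Si](C)(C)C(C)(C)C)C=C)[C@H](O[Si](C)(C)C(C)(C)C)/C(C)=C\I | intermediate
21 | B-alkyl-9-BBN borane from 20 (boron on C2) | C=C1C(=O)O[C@H]([C@@H]1[C@@H](OC(=O)[C@H](C)CC)C[C@@H](CO[Si](C)(C)C(C)(C)C)CCB1C2CCCC1CCC2)[C@H](O[Si](C)(C)C(C)(C)C)/C(C)=C\I | intermediate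
22 | 9,15-bis-O-TBS ether of the target | C=C1C(=O)O[C@@H]2[C@@H]1[C@@H](OC(=O)[C@H](C)CC)C[C@@H](CO[Si](C)(C)C(C)(C)C)CC/C=C(/C)[C@H]2O[Si](C)(C)C(C)(C)C | intermediate
23 | target CNP0147756.3 | C=C1C(=O)O[C@@H]2[C@@H]1[C@@H](OC(=O)[C@H](C)CC)C[C@@H](CO)CC/C=C(/C)[C@H]2O | target

## Step count and risks

Total step count: 14. Longest linear sequence: 10 steps (1, 4, 5, 8, 9, 10, 11, 12, 13, 14).

**Step 13 (ten-membered ring by B-alkyl Suzuki–Miyaura coupling).** Medium-ring strain, oligomerisation and a competing intramolecular Heck reaction of the vinylpalladium species onto the exo-methylene are all possible. The fallback sets out from 14 and 6 and returns at 22; it makes C1–C2 first and closes the ring at C6–C7. Lactol 6 is hydroborated with 9-BBN-H (2.2 equiv, the first equivalent being consumed by the hydroxyl) and coupled intermolecularly with vinyl iodide 14 (PdCl2(dppf), Cs2CO3) to give the C1–C2-linked lactol F1, before any exo-methylene exists. Ph3PBr2 converts its primary allylic silyl ether into the allylic bromide F2; the anomeric bromide formed alongside reverts to the lactol on aqueous work-up. Indium in THF–H2O at high dilution then closes the ring by intramolecular Barbier allylation to the macrocyclic diol F3. TBSCl silylates the primary alcohol to the mono-silyl ether F4, and Mitsunobu esterification with 19 gives 22 (DCC/DMAP instead if the macrocyclic allylation delivers the 6S alcohol).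

**Step 8 (enantioselective vinylogous aldol).** The ee and threo selectivity with an α-branched, isomerisation-prone Z-iodoenal and a 3-substituted silyloxyfuran are uncertain, as is clean silyl transfer. The fallback sets out from 9 and 13 and returns at 14; it replaces asymmetric catalysis by a racemic reaction and resolution. Stoichiometric BF3·OEt2 in CH2Cl2 at −78 °C gives the racemic threo alcohol F5. TBSOTf and 2,6-lutidine convert it into racemic 14, which is resolved by preparative chiral chromatography; the antipode F6 is set aside.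

**Step 12 (Mitsunobu inversion at hindered C6).** Elimination, participation of the lactone carbonyl, or prior translactonisation of the 6-hydroxy lactone could intervene. The fallback sets out from 18 and returns at 20; it uses sulfonate activation and carboxylate displacement. MsCl and Et3N give the C6 mesylate F7, and SN2 displacement with caesium (2R)-2-methylbutanoate (from 19 and Cs2CO3, 18-crown-6, toluene, 80 °C) gives 20 with inversion.

## Further compounds

F1 | step 13 | (5R)-3-{[(TBS)oxy]methyl}-5-[(1R,2Z)-1-[(TBS)oxy]-5-[(3S)-5-hydroxyoxolan-3-yl]-2-methylpent-2-en-1-yl]furan-2(5H)-one | O=C1O[C@H](C=C1CO[Si](C)(C)C(C)(C)C)[C@H](O[Si](C)(C)C(C)(C)C)/C(C)=C\CC[C@H]1CC(O)OC1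
F2 | step 13 | (5R)-3-(bromomethyl)-5-[(1R,2Z)-1-[(TBS)oxy]-5-[(3S)-5-hydroxyoxolan-3-yl]-2-methylpent-2-en-1-yl]furan-2(5H)-one | O=C1O[C@H](C=C1CBr)[C@H](O[Si](C)(C)C(C)(C)C)/C(C)=C\CC[C@H]1CC(O)OC1
F3 | step 13 | macrocyclic (6R)-6,15-diol, 9-O-TBS ether (6-epi-6-deacyl-22 with free C15–OH) | C=C1C(=O)O[C@@H]2[C@@H]1[C@H](O)C[C@@H](CO)CC/C=C(/C)[C@H]2O[Si](C)(C)C(C)(C)C
F4 | step 13 | 15-O-TBS ether of F3 | C=C1C(=O)O[C@@H]2[C@@H]1[C@H](O)C[C@@H](CO[Si](C)(C)C(C)(C)C)CC/C=C(/C)[C@H]2O[Si](C)(C)C(C)(C)C
F5 | step 8 | racemic threo 3-{[(TBS)oxy]methyl}-5-[(2Z)-1-hydroxy-3-iodo-2-methylprop-2-en-1-yl]furan-2(5H)-one (drawn as the 5R,1′R enantiomer) | O=C1O[C@H](C=C1CO[Si](C)(C)C(C)(C)C)[C@H](O)/C(C)=C\I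
F6 | step 8 | (5S,1′S)-enantiomer of 14 | O=C1O[C@@H](C=C1CO[Si](C)(C)C(C)(C)C)[C@@H](O[Si](C)(C)C(C)(C)C)/C(C)=C\I
F7 | step 12 | (6R)-methanesulfonate of 18 | C=C1C(=O)O[C@H]([C@@H]1[C@H](OS(C)(=O)=O)C[C@@H](CO[Si](C)(C)C(C)(C)C)C=C)[C@H](O[Si](C)(C)C(C)(C)C)/C(C)=C\I
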